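## Retrosynthetic overview

1. Target 15 ⇒ C12–C13 sp3–sp2 coupling of the C12 zinc reagent from iodo acetate 10 with (Z)-3-iodobut-2-enoic acid 12; the Z geometry is fixed beforehand by anti hydroiodination of but-2-ynoic acid.
2. The 8(17)-methylene and the C9–H stereocentre ⇒ β,γ-unsaturated acid 6. Key step: thermal pericyclic decarboxylation (retro-ene, six-centre 1,5-hydrogen shift with loss of CO2) that removes C13, moves the C8=C9 double bond to the exocyclic position and sets C9.
3. 6 ⇒ aromatic ring C of O-methylpodocarpic acid cut between C12 and C13 by Birch reduction, ozonolysis of the enol ether and Pinnick oxidation (C12 stays as the side-chain ester carbon, C14 becomes C17).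
4. C4, C5 and C10 are bought in (+)-podocarpic acid 1; C19 goes from CO2H to CH2OAc (LiAlH4, then Ac2O after selective iodination at C12).
5. Rings: none is formed; rings A and B come intact from 1 and aromatic ring C is dismantled.

Assumption: (+)-podocarpic acid is taken as an inexpensive catalogue resin acid; podocarpane/labdane numbering (C1 to C20) is used for all compounds.

## Route

Step 1
Reactants: 1 (+)-podocarpic acid
Product: 2 O-methylpodocarpic acid (12-methoxypodocarpa-8,11,13-trien-19-oic acid)
Conditions: Me2SO4 (1.3 equiv), NaOH (2.5 equiv), H2O–MeOH, 0 °C to rt; then HCl to pH 2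
Reagents that add atoms: dimethyl sulfate, COS(=O)(=O)OC
Why: Williamson ether synthesis on the phenoxide; the hindered axial tertiary carboxylate is not alkylated in water and no stereocentre is touched.

Step 2
Reactants: 2 O-methylpodocarpic acid
Product: 3 Birch diene acid (12-methoxypodocarpa-8,12-dien-19-oic acid)
Conditions: Li (12 equiv), NH3 (l)–THF–t-BuOH, −78 to −33 °C; NH4Cl; cold work-up at pH 5 to 6
Reagents that add atoms: none
Why: Birch reduction of the anisole ring leaves the double bonds on the methoxy-bearing carbon (C12=C13, enol ether) and between the two ring-fusion carbons (C8=C9), as in the estradiol methyl ether series; the carboxylate is inert and no stereocentre is made or touched.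

Step 3
Reactants: 3 Birch diene acid
Product: 5 seco aldehyde ester (12-methoxy-12,13-dioxo-12,13-secopodocarp-8-en-19-oic acid), via methoxy hydroperoxide 4 (not isolated)
Conditions: O3 (1.0 equiv), CH2Cl2–MeOH 4:1, pyridine, −78 °C; then Me2S, −78 °C to rt
Reagents that add atoms: ozone, [O-][O+]=O
Why: Ozonolysis (1,3-dipolar cycloaddition, Criegee cleavage) takes the electron-rich enol ether in preference to the hindered tetrasubstituted C8=C9 bond, giving the C12 methyl ester and, after methanol trapping and Me2S reduction, the C13 aldehyde.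

Step 4
Reactants: 5 seco aldehyde ester
Product: 6 seco diacid monoester (12-methoxy-12-oxo-12,13-secopodocarp-8-ene-13,19-dioic acid)
Conditions: NaClO2, NaH2PO4, 2-methylbut-2-ene, t-BuOH–H2O, 0 °C to rt
Reagents that add atoms: sodium chlorite NaClO2, [Na+].[O-]Cl=O
Why: Pinnick oxidation turns the aldehyde into the acid under buffered conditions that do not move the β,γ double bond, and the scavenger keeps HOCl away from the alkene.

Step 5
Reactants: 6 seco diacid monoester
Product: 7 methylene ester acid (12-methoxy-12-oxo-13,14,15,16-tetranorlabd-8(17)-en-19-oic acid)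
Conditions: Ph2O (0.02 M), 245 °C, Ar, 1 h
Reagents that add atoms: none
Why: Thermal retro-ene decarboxylation of a β,γ-unsaturated acid (concerted six-membered transition state, a 1,5-hydrogen shift from O to C9 with extrusion of CO2): the hydrogen is delivered to the α face of C9, anti to the axial C10 methyl, so the new C9–H bond is axial and the CH2CO2Me chain equatorial (9S), while the double bond moves to C8=C17; the ester arm has no O–H and cannot react.

Step 6
Reactants: 7 methylene ester acid
Product: 8 diol (13,14,15,16-tetranorlabd-8(17)-ene-12,19-diol)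
Conditions: LiAlH4 (4 equiv), THF, reflux; then H2O, 15% aq. NaOH, H2O
Reagents that add atoms: none
Why: Hydride reduction of the methyl ester and of the hindered C19 acid to the two primary alcohols; the alkene and all stereocentres are untouched, and the basic work-up avoids acid-induced cyclisation of the 8(17)-en-12-ol to the 8,12-ether.

Step 7
Reactants: 8 diol
Product: 9 iodo alcohol (12-iodo-13,14,15,16-tetranorlabd-8(17)-en-19-ol)
Conditions: PPh3 (1.15 equiv), I2 (1.1 equiv), imidazole (1.5 equiv), premixed, CH2Cl2, 0 °C, 1 h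
Reagents that add atoms: iodine, [I][I]
Why: Appel-type iodination by SN2 displacement of the oxyphosphonium occurs only at the unhindered C12 alcohol because the axial neopentyl C19 alcohol cannot be displaced; premixing leaves no free iodine for iodoetherification of the alkene.

Step 8
Reactants: 9 iodo alcohol
Product: 10 iodo acetate (12-iodo-13,14,15,16-tetranorlabd-8(17)-en-19-yl acetate)
Conditions: Ac2O (1.5 equiv), Et3N, DMAP (5 mol %), CH2Cl2, 0 °C to rt, 2 h
Reagents that add atoms: acetic anhydride, CC(=O)OC(C)=O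
Why: DMAP-catalysed acylation of the neopentyl alcohol installs the final acetate, which also removes the acidic O–H before the organozinc is made.

Step 9
Reactants: 11 but-2-ynoic acid
Product: 12 (Z)-3-iodobut-2-enoic acid
Conditions: NaI (1.6 equiv), AcOH, 115 °C, 3 h
Reagents that add atoms: sodium iodide NaI, [Na+].[I-]
Why: Conjugate hydroiodination of the ynoic acid adds H and iodine anti, which places iodine cis to CO2H and gives the Z isomer only.

Step 10
Reactants: 10 iodo acetate; 12 (Z)-3-iodobut-2-enoic acid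
Product: 15 (13Z)-19-acetoxylabda-8(17),13-dien-15-oic acid (target), via alkylzinc iodide 13 (not isolated), via sodium iodobutenoate 14 (not isolated)
Conditions: (a) 10, Zn dust (activated with BrCH2CH2Br and Me3SiCl), LiCl, THF, 40 °C; (b) 12, NaH (1.0 equiv), THF–DMA, 0 °C; (c) a + b, Pd(OAc)2 (3 mol %), SPhos (6 mol %), 25 to 40 °C; aq. HCl to pH 3
Reagents that add atoms: none
Why: Negishi sp3–sp2 cross-coupling: oxidative addition of zerovalent palladium into the vinyl carbon–iodine bond and reductive elimination both retain the alkene geometry, so C12 ends cis to CO2H (13Z); the acetate and the exocyclic alkene tolerate the alkylzinc.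

## Compound list

1 | (+)-podocarpic acid, (4S,5R,10S)-12-hydroxypodocarpa-8,11,13-trien-19-oic acid (4β axial CO2H, 4α CH3, 5α H, 10β CH3) | c1cc(O)cc2c1CC[C@H]1[C@@](C)(C(=O)O)CCC[C@]21C | starting material
2 | O-methylpodocarpic acid, (4S,5R,10S)-12-methoxypodocarpa-8,11,13-trien-19-oic acid | c1cc(OC)cc2c1CC[C@H]1[C@@](C)(C(=O)O)CCC[C@]21C | intermediate
3 | (4S,5R,10S)-12-methoxypodocarpa-8,12-dien-19-oic acid | C1C=C(OC)CC2=C1CC[C@H]1[C@@](C)(C(=O)O)CCC[C@]21C | intermediate
4 | (4S,5R,10S)-13-hydroperoxy-12,13-dimethoxy-12-oxo-12,13-secopodocarp-8-en-19-oic acid (C13 epimers) | COC(OO)CC1CC[C@H]2[C@@](C)(C(=O)O)CCC[C@]2(C)C=1CC(=O)OC | intermediate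
5 | (4S,5R,10S)-12-methoxy-12,13-dioxo-12,13-secopodocarp-8-en-19-oic acid (CH2CO2Me on C9, CH2CHO on C8, C8=C9) | O=CCC1CC[C@H]2[C@@](C)(C(=O)O)CCC[C@]2(C)C=1CC(=O)OC | intermediate
6 | (4S,5R,10S)-12-methoxy-12-oxo-12,13-secopodocarp-8-ene-13,19-dioic acid | OC(=O)CC1CC[C@H]2[C@@](C)(C(=O)O)CCC[C@]2(C)C=1CC(=O)OC | intermediate
7 | (4S,5R,9S,10R)-12-methoxy-12-oxo-13,14,15,16-tetranorlabd-8(17)-en-19-oic acid | C=C1CC[C@H]2[C@@](C)(C(=O)O)CCC[C@]2(C)[C@H]1CC(=O)OC | intermediate
8 | (4S,5R,9S,10R)-13,14,15,16-tetranorlabd-8(17)-ene-12,19-diol | C=C1CC[C@H]2[C@@](C)(CO)CCC[C@]2(C)[C@H]1CCO | intermediate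
9 | (4S,5R,9S,10R)-12-iodo-13,14,15,16-tetranorlabd-8(17)-en-19-ol | C=C1CC[C@H]2[C@@](C)(CO)CCC[C@]2(C)[C@H]1CCI | intermediate
10 | (4S,5R,9S,10R)-12-iodo-13,14,15,16-tetranorlabd-8(17)-en-19-yl acetate | C=C1CC[C@H]2[C@@](C)(COC(C)=O)CCC[C@]2(C)[C@H]1CCI | intermediate
11 | but-2-ynoic acid | CC#CC(=O)O | starting material
12 | (Z)-3-iodobut-2-enoic acid | I/C(C)=C\C(=O)O | intermediate
13 | [(4S,5R,9S,10R)-19-acetoxy-13,14,15,16-tetranorlabd-8(17)-en-12-yl]zinc iodide | C=C1CC[C@H]2[C@@](C)(COC(C)=O)CCC[C@]2(C)[C@H]1CC[Zn]I | intermediate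
14 | sodium (Z)-3-iodobut-2-enoate | I/C(C)=C\C(=O)[O-].[Na+] | intermediate
15 | (4S,5R,9S,10R,13Z)-19-acetoxylabda-8(17),13-dien-15-oic acid | C=C1CC[C@H]2[C@@](C)(COC(C)=O)CCC[C@]2(C)[C@H]1CC/C(C)=C\C(=O)O | target

## Step count and risks

Total step count: 10. Longest linear sequence: 9 (steps 1 to 8, then step 10).

Three steps most likely to fail:

Step 3 may fail if ozone also cuts the tetrasubstituted C8=C9 bond. The fallback sets out from 3 and comes back at 5. The enol ether alone is dihydroxylated with OsO4 (2 mol %) and N-methylmorpholine N-oxide in acetone–water, since the tetrasubstituted alkene is inert to OsO4; loss of methanol gives the α-ketol 13-hydroxy-12-oxopodocarp-8-en-19-oic acid F1. Cleavage of the ketol C12–C13 bond with Pb(OAc)4 in MeOH–benzene then gives ester aldehyde 5, and the route continues at step 4.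

Step 5 may deliver hydrogen to both faces of C9 at 245 °C. The fallback sets out from crude 7 (as a C9-epimer mixture) and comes back at 7. Ozonolysis of the exocyclic methylene (O3, then Me2S) gives the 8-ketone 12-methoxy-8,12-dioxo-13,14,15,16,17-pentanorlabdan-19-oic acid F2. Its C9 centre is now α to a carbonyl and is equilibrated with NaOMe in MeOH to the equatorial (9R) side chain. Wittig methylenation with excess Ph3P=CH2 in THF returns stereopure 7.

Step 10 may fail because the alkylzinc has to couple with an unprotected carboxylate. The fallback sets out from iodo alcohol 9 and comes back at 15, building the enoate by SN2 alkylation and syn carbocupration instead: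
- Lithium acetylide–ethylenediamine in DMSO displaces the iodide to give the alkyne 15,16-dinorlabd-8(17)-en-13-yn-19-ol F3.
- n-BuLi (2.2 equiv), then ClCO2Me, gives the alkynoate carbonate methyl 19-(methoxycarbonyloxy)-16-norlabd-8(17)-en-13-yn-15-oate F4.
- Me2CuLi (from MeLi and CuI) at −78 °C adds syn across the triple bond to give only the Z enoate methyl (13Z)-19-(methoxycarbonyloxy)labda-8(17),13-dien-15-oate F5.
- LiOH in THF–H2O cleaves the ester and the carbonate to (13Z)-19-hydroxylabda-8(17),13-dien-15-oic acid F6.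
- Ac2O–pyridine with aqueous work-up gives 15.

## Further compounds

F1 | step 3 | 13-hydroxy-12-oxopodocarp-8-en-19-oic acid (C13 epimers) | C1C(O)C(=O)CC2=C1CC[C@H]1[C@@](C)(C(=O)O)CCC[C@]21C
F2 | step 5 | (4S,5R,9R,10S)-12-methoxy-8,12-dioxo-13,14,15,16,17-pentanorlabdan-19-oic acid | O=C1CC[C@H]2[C@@](C)(C(=O)O)CCC[C@]2(C)[C@H]1CC(=O)OC
F3 | step 10 | (4S,5R,9S,10R)-15,16-dinorlabd-8(17)-en-13-yn-19-ol | C=C1CC[C@H]2[C@@](C)(CO)CCC[C@]2(C)[C@H]1CCC#C
F4 | step 10 | methyl (4S,5R,9S,10R)-19-(methoxycarbonyloxy)-16-norlabd-8(17)-en-13-yn-15-oate | C=C1CC[C@H]2[C@@](C)(COC(=O)OC)CCC[C@]2(C)[C@H]1CCC#CC(=O)OC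
F5 | step 10 | methyl (4S,5R,9S,10R,13Z)-19-(methoxycarbonyloxy)labda-8(17),13-dien-15-oate | C=C1CC[C@H]2[C@@](C)(COC(=O)OC)CCC[C@]2(C)[C@H]1CC/C(C)=C\C(=O)OC
F6 | step 10 | (4S,5R,9S,10R,13Z)-19-hydroxylabda-8(17),13-dien-15-oic acid | C=C1CC[C@H]2[C@@](C)(CO)CCC[C@]2(C)[C@H]1CC/C(C)=C\C(=O)O
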